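**Retrosynthetic overview**

- Calycopterin 17 comes from the 3,5,6,7,8-pentamethoxy-4'-benzyloxyflavone 15 by one BCl3 treatment (5-O-methyl peri to C4=O, and the benzyl group), and 15 from the 3-iodoflavone 14 by copper C–O coupling at C3.
- 14 comes from the ynone 12 by ICl-induced closure of the O1–C2 bond with loss of one methyl group. Ring C is the only ring formed; rings A and B are bought.
- The feature the route rests on: ring A carries an unbroken run of oxygens at C8a (O1), C5, C6, C7 and C8. In the open form these are five methoxyls on one benzene ring whose mirror plane passes through the acyl-bearing carbon, so the two ortho oxygens (future O1 and future C5–O) are interchangeable, and the iodine placed on C3 marks the C3 methoxyl.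
- 12 comes from pentamethoxybenzaldehyde 8 and alkyne 9 (acetylide addition, MnO2). 8 comes from pentamethoxybenzene 5, and 5 from 1,2,3,4-tetramethoxybenzene 1.

Key step: step 6

Remark: alcohol 11 is formed as a racemate; its single stereocentre is removed in step 5, and the target has no stereocentre.

**Step 1**
Reactants: 1 1,2,3,4-tetramethoxybenzene
Product: 4 2,3,4,5-tetramethoxyphenol, via (2,3,4,5-tetramethoxyphenyl)lithium 2 (not isolated), via lithium trimethoxy(2,3,4,5-tetramethoxyphenyl)borate 3 (not isolated)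
Conditions: n-BuLi, TMEDA, THF, 0 °C; B(OMe)3, −78 °C to rt; then AcOH, 30% H2O2, 0 °C to rt
Reagents that add atoms: hydrogen peroxide OO; n-butyllithium [Li]CCCC and trimethyl borate COB(OC)OC (atoms in intermediates 2 and 3 only)
Why: Directed ortho-lithiation beside a methoxyl (the two free positions of 1 are equivalent), borylation, and oxidative aryl migration from boron to oxygen should place the fifth oxygen exactly at the lithiated carbon.

**Step 2**
Reactants: 4 2,3,4,5-tetramethoxyphenol
Product: 5 pentamethoxybenzene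
Conditions: MeI, K2CO3, acetone, reflux
Reagents that add atoms: iodomethane CI
Why: Williamson ether synthesis on the only free phenol should give the symmetric pentamethyl ether.

**Step 3**
Reactants: 5 pentamethoxybenzene
Product: 8 2,3,4,5,6-pentamethoxybenzaldehyde, via (pentamethoxyphenyl)lithium 6 (not isolated), via lithium (dimethylamino)(pentamethoxyphenyl)methanolate 7 (not isolated)
Conditions: n-BuLi, TMEDA, THF, 0 °C; DMF, 0 °C to rt; then H2O
Reagents that add atoms: N,N-dimethylformamide CN(C)C=O; n-butyllithium [Li]CCCC (lithium in intermediates 6 and 7 only)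
Why: Directed ortho-metalation removes the single ring hydrogen, which is flanked by two methoxyls, and formylation of the aryllithium with DMF should give the aldehyde after hydrolysis of the hemiaminal alkoxide.

**Step 4**
Reactants: 8 2,3,4,5,6-pentamethoxybenzaldehyde; 9 1-(benzyloxy)-4-ethynylbenzene
Product: 11 3-[4-(benzyloxy)phenyl]-1-(pentamethoxyphenyl)prop-2-yn-1-ol (racemic), via lithium [4-(benzyloxy)phenyl]acetylide 10 (not isolated)
Conditions: 9, n-BuLi, THF, −78 °C; then 8, −78 to 0 °C; then H2O
Reagents that add atoms: n-butyllithium [Li]CCCC (lithium in intermediate 10 only)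
Why: 1,2-Addition of a lithium acetylide to an aldehyde should proceed cleanly despite the two ortho methoxyls; the carbinol centre is formed without control because it is oxidized in the next step.

**Step 5**
Reactants: 11 3-[4-(benzyloxy)phenyl]-1-(pentamethoxyphenyl)prop-2-yn-1-ol
Product: 12 3-[4-(benzyloxy)phenyl]-1-(pentamethoxyphenyl)prop-2-yn-1-one
Conditions: activated MnO2, CH2Cl2, rt
Reagents that add atoms: none
Why: MnO2 oxidation of a doubly activated (benzylic and propargylic) alcohol should give the ynone without touching the aryl or benzyl ethers.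

**Step 6**
Reactants: 12 3-[4-(benzyloxy)phenyl]-1-(pentamethoxyphenyl)prop-2-yn-1-one
Product: 14 2-[4-(benzyloxy)phenyl]-3-iodo-5,6,7,8-tetramethoxy-4H-chromen-4-one, via O-methyl chromenylium chloride 13 (not isolated)
Conditions: ICl (1.2 equiv), CH2Cl2, −78 °C, dark; then aq. Na2S2O3
Reagents that add atoms: iodine monochloride ClI
Why: ICl transfers an iodonium ion to the triple bond of 12, and the oxygen of one ortho methoxyl attacks the alkyne carbon that carries the 4-benzyloxyphenyl group, which closes the O1–C2 bond and gives the O-methyl oxonium chloride 13; chloride then removes the methyl group by SN2 displacement as chloromethane and leaves iodine on C3. The closest known reaction is the ICl-induced cyclization of ortho-methoxyaryl alkynones to 3-iodochromones. Ring C closes in the 6-endo-dig mode, and no stereocentre is formed. The step needs 6-endo over 5-exo selectivity, which should hold because the positive charge of the activated alkyne sits on the carbon benzylic to the para-alkoxyphenyl donor and not on the carbon next to the carbonyl, so an aurone-type closure is disfavoured. No choice between nucleophiles arises, because the mirror plane of the pentamethoxyphenyl ketone makes both ortho methoxyls identical, and the one left over becomes the C5 methoxyl. Chemoselectivity against iodination of ring B ortho to the benzyloxy group should be secured by the low temperature, the small excess of ICl and the fast intramolecular trapping, while ring A has no free C–H.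

**Step 7**
Reactants: 14 2-[4-(benzyloxy)phenyl]-3-iodo-5,6,7,8-tetramethoxy-4H-chromen-4-one
Product: 15 2-[4-(benzyloxy)phenyl]-3,5,6,7,8-pentamethoxy-4H-chromen-4-one
Conditions: CuI (20 mol%), 3,4,7,8-tetramethyl-1,10-phenanthroline (40 mol%), Cs2CO3, MeOH, toluene, 100 °C, sealed tube
Reagents that add atoms: methanol CO
Why: Ullmann-type copper-catalysed C–O coupling of a C(sp2)–I bond with methanol, known for aryl and vinyl iodides under phenanthroline-ligated CuI with Cs2CO3, should replace the iodine on C3 by methoxyl, the carbonate base keeping free methoxide low so that ring C is not opened by addition at C2.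

**Step 8**
Reactants: 15 2-[4-(benzyloxy)phenyl]-3,5,6,7,8-pentamethoxy-4H-chromen-4-one
Product: 17 calycopterin (5-hydroxy-2-(4-hydroxyphenyl)-3,6,7,8-tetramethoxy-4H-chromen-4-one), via bis(dichloroboryl) ether 16 (not isolated)
Conditions: BCl3 (4 equiv), pentamethylbenzene (3 equiv), CH2Cl2, −78 to 0 °C; then H2O
Reagents that add atoms: boron trichloride ClB(Cl)Cl (boron and chlorine in intermediate 16 only)
Why: BCl3 binds the C4 carbonyl and the peri C5 methoxyl in a six-membered chelate from which chloride removes the methyl group (chelation-controlled Lewis acid demethylation), and the same reagent cleaves the benzyl aryl ether while pentamethylbenzene traps the benzyl cation by Friedel–Crafts alkylation; the methoxyls on C6, C7 and C8 are not chelated, and the C3 methoxyl, which could only form a five-membered chelate, should survive at low temperature.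

**Compound list**

1 | 1,2,3,4-tetramethoxybenzene | COc1ccc(OC)c(OC)c1OC | starting material
2 | (2,3,4,5-tetramethoxyphenyl)lithium | [Li]c1cc(OC)c(OC)c(OC)c1OC | intermediate (not isolated)
3 | lithium trimethoxy(2,3,4,5-tetramethoxyphenyl)borate | [Li+].CO[B-](OC)(OC)c1cc(OC)c(OC)c(OC)c1OC | intermediate (not isolated)
4 | 2,3,4,5-tetramethoxyphenol | Oc1cc(OC)c(OC)c(OC)c1OC | intermediate
5 | pentamethoxybenzene | COc1cc(OC)c(OC)c(OC)c1OC | intermediate
6 | (pentamethoxyphenyl)lithium | [Li]c1c(OC)c(OC)c(OC)c(OC)c1OC | intermediate (not isolated)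
7 | lithium (dimethylamino)(pentamethoxyphenyl)methanolate (racemic) | [Li+].[O-]C(N(C)C)c1c(OC)c(OC)c(OC)c(OC)c1OC | intermediate (not isolated)
8 | 2,3,4,5,6-pentamethoxybenzaldehyde | O=Cc1c(OC)c(OC)c(OC)c(OC)c1OC | intermediate
9 | 1-(benzyloxy)-4-ethynylbenzene | C#Cc1ccc(OCc2ccccc2)cc1 | starting material
10 | lithium [4-(benzyloxy)phenyl]acetylide | [Li]C#Cc1ccc(OCc2ccccc2)cc1 | intermediate (not isolated)
11 | 3-[4-(benzyloxy)phenyl]-1-(pentamethoxyphenyl)prop-2-yn-1-ol (racemic) | OC(C#Cc1ccc(OCc2ccccc2)cc1)c1c(OC)c(OC)c(OC)c(OC)c1OC | intermediate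
12 | 3-[4-(benzyloxy)phenyl]-1-(pentamethoxyphenyl)prop-2-yn-1-one | O=C(C#Cc1ccc(OCc2ccccc2)cc1)c1c(OC)c(OC)c(OC)c(OC)c1OC | intermediate
13 | 2-[4-(benzyloxy)phenyl]-3-iodo-5,6,7,8-tetramethoxy-1-methyl-4-oxo-4H-chromen-1-ium chloride | [Cl-].C[O+]1C(c2ccc(OCc3ccccc3)cc2)=C(I)C(=O)c2c(OC)c(OC)c(OC)c(OC)c21 | intermediate (not isolated)
14 | 2-[4-(benzyloxy)phenyl]-3-iodo-5,6,7,8-tetramethoxy-4H-chromen-4-one | COc1c(OC)c(OC)c2c(=O)c(I)c(-c3ccc(OCc4ccccc4)cc3)oc2c1OC | intermediate
15 | 2-[4-(benzyloxy)phenyl]-3,5,6,7,8-pentamethoxy-4H-chromen-4-one | COc1c(OC)c(OC)c2c(=O)c(OC)c(-c3ccc(OCc4ccccc4)cc3)oc2c1OC | intermediate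
16 | 5-(dichloroboryloxy)-2-[4-(dichloroboryloxy)phenyl]-3,6,7,8-tetramethoxy-4H-chromen-4-one | COc1c(OC)c(OB(Cl)Cl)c2c(=O)c(OC)c(-c3ccc(OB(Cl)Cl)cc3)oc2c1OC | intermediate (not isolated)
17 | calycopterin, 5-hydroxy-2-(4-hydroxyphenyl)-3,6,7,8-tetramethoxy-4H-chromen-4-one | COc1c(OC)c(O)c2c(=O)c(OC)c(-c3ccc(O)cc3)oc2c1OC | target

**Step count**

Total steps: 8. Longest linear sequence: 8 steps, from 1 to 17; alkyne 9 enters as a purchased material in step 4.

**Steps most likely to fail**

1. Step 7. Carbon–oxygen bond formation at C3 is hindered by the C2 aryl group and the C4 carbonyl, so it may be slow. Reductive loss of iodine, or addition of methoxide at C2 with opening of ring C, could then take over. Fallback, setting out from 14 and returning at 15: iodine–magnesium exchange with iPrMgCl·LiCl in THF at −40 °C should give [2-(4-benzyloxyphenyl)-5,6,7,8-tetramethoxy-4-oxo-4H-chromen-3-yl]magnesium chloride F1. B(OMe)3 should trap it as dimethyl [2-(4-benzyloxyphenyl)-5,6,7,8-tetramethoxy-4-oxo-4H-chromen-3-yl]boronate F2. Oxidation in the same flask with AcOH and H2O2 should give the flavonol 2-[4-(benzyloxy)phenyl]-3-hydroxy-5,6,7,8-tetramethoxy-4H-chromen-4-one F3. Methylation of its only free hydroxyl with MeI and K2CO3 in acetone should then give 15.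

2. Step 6. Electrophilic iodination of ring B ortho to the benzyloxy group, or closure in the 5-exo mode, may compete with the wanted 6-endo closure. Fallback, setting out from 8 and returning at 14, in which ring closure and iodination are separated:
   - BCl3 (1.1 equiv, CH2Cl2, −78 to 0 °C) should cleave one of the two equivalent ortho methoxyls through the chelate 2-(dichloroboryloxy)-3,4,5,6-tetramethoxybenzaldehyde F4 and give, after water, 2-hydroxy-3,4,5,6-tetramethoxybenzaldehyde F5.
   - Two equivalents of acetylide 10 should give the diol 2-{3-[4-(benzyloxy)phenyl]-1-hydroxyprop-2-yn-1-yl}-3,4,5,6-tetramethoxyphenol F6.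
   - MnO2 in CH2Cl2 should give the ortho-hydroxyaryl ynone 3-[4-(benzyloxy)phenyl]-1-(2-hydroxy-3,4,5,6-tetramethoxyphenyl)prop-2-yn-1-one F7.
   - Catalytic DMAP in DMF should close ring C by 6-endo oxa-Michael addition to 2-[4-(benzyloxy)phenyl]-5,6,7,8-tetramethoxy-4H-chromen-4-one F8.
   - LiN(iPr)2 in THF at −78 °C should lithiate C3 to give 2-[4-(benzyloxy)phenyl]-3-lithio-5,6,7,8-tetramethoxy-4H-chromen-4-one F9, and I2 should then give 14.

3. Step 8. Excess Lewis acid may demethylate further at the C3 or C6 methoxyl, or the benzyl cation may be transferred to a ring carbon, while both ethers are cleaved in one operation. Fallback, setting out from 15 and returning at 16 and then 17, in which the two deprotections are separated: hydrogenolysis (H2, Pd/C, EtOAc, rt) should remove the benzyl group and give 2-(4-hydroxyphenyl)-3,5,6,7,8-pentamethoxy-4H-chromen-4-one F10. A limited amount of BCl3 (2.5 equiv, CH2Cl2, −78 to 0 °C), now without any benzyl cation to control, should form 16, and water should release 17.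

**Further compounds**

F1 | step 7 | [2-(4-benzyloxyphenyl)-5,6,7,8-tetramethoxy-4-oxo-4H-chromen-3-yl]magnesium chloride | COc1c(OC)c(OC)c2c(=O)c([Mg]Cl)c(-c3ccc(OCc4ccccc4)cc3)oc2c1OC
F2 | step 7 | dimethyl [2-(4-benzyloxyphenyl)-5,6,7,8-tetramethoxy-4-oxo-4H-chromen-3-yl]boronate | COc1c(OC)c(OC)c2c(=O)c(B(OC)OC)c(-c3ccc(OCc4ccccc4)cc3)oc2c1OC
F3 | step 7 | 2-[4-(benzyloxy)phenyl]-3-hydroxy-5,6,7,8-tetramethoxy-4H-chromen-4-one | COc1c(OC)c(OC)c2c(=O)c(O)c(-c3ccc(OCc4ccccc4)cc3)oc2c1OC
F4 | step 6 | 2-(dichloroboryloxy)-3,4,5,6-tetramethoxybenzaldehyde | O=Cc1c(OB(Cl)Cl)c(OC)c(OC)c(OC)c1OC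
F5 | step 6 | 2-hydroxy-3,4,5,6-tetramethoxybenzaldehyde | O=Cc1c(O)c(OC)c(OC)c(OC)c1OC
F6 | step 6 | 2-{3-[4-(benzyloxy)phenyl]-1-hydroxyprop-2-yn-1-yl}-3,4,5,6-tetramethoxyphenol (racemic) | OC(C#Cc1ccc(OCc2ccccc2)cc1)c1c(O)c(OC)c(OC)c(OC)c1OC
F7 | step 6 | 3-[4-(benzyloxy)phenyl]-1-(2-hydroxy-3,4,5,6-tetramethoxyphenyl)prop-2-yn-1-one | O=C(C#Cc1ccc(OCc2ccccc2)cc1)c1c(O)c(OC)c(OC)c(OC)c1OC
F8 | step 6 | 2-[4-(benzyloxy)phenyl]-5,6,7,8-tetramethoxy-4H-chromen-4-one | COc1c(OC)c(OC)c2c(=O)cc(-c3ccc(OCc4ccccc4)cc3)oc2c1OC
F9 | step 6 | 2-[4-(benzyloxy)phenyl]-3-lithio-5,6,7,8-tetramethoxy-4H-chromen-4-one | COc1c(OC)c(OC)c2c(=O)c([Li])c(-c3ccc(OCc4ccccc4)cc3)oc2c1OC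
F10 | step 8 | 2-(4-hydroxyphenyl)-3,5,6,7,8-pentamethoxy-4H-chromen-4-one | COc1c(OC)c(OC)c2c(=O)c(OC)c(-c3ccc(O)cc3)oc2c1OC
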